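## Retrosynthetic overview

1. Target 16 ← cation exchange and hydrogenolysis of four benzyl ethers ← 3-O-sulfation ← methanolysis of 3-acetoxyflavone 12. Rings A and B are bought in; ring C is the only ring made.
2. Ring C ← C4–C4a bond by intramolecular Friedel–Crafts acylation of 2-acetoxy-3-aryl-3-aryloxyacrylic acid 10, in which O1–C2 is already present as the enol ether and the C3 oxygen as an enol acetate.
3. Feature used: C4a of ring A is ortho to C8a (which carries O1) and to the C5 oxygen, and para to the C7 oxygen. In the 3,4,5-tris(benzyloxy)phenoxy ring of 10 the two carbons ortho to the ether oxygen are equivalent by symmetry, so acylation can give only the 5,6,7-trioxygenated chromone.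
4. 10 ← tert-butyl enol acetate 9 ← α-keto ester 8 ← hydroxy ester 7 ← benzylic opening of glycidate 6 by phenol 3 (sets the future O1–C2 bond).
5. 6 ← aldehyde 4 + chloroacetate 5 (Darzens); 3 ← aldehyde 1 (Baeyer–Villiger/Dakin-type oxidation).

Key step: step 7

Assumption: the target is taken as the free hydrogen sulfate as drawn; the sulfate is carried as its triethylammonium salt and protonated only at the very end by cold cation exchange, because aryl hydrogen sulfates hydrolyse under their own acidity.
Remark: compounds 6–8 are racemic and 6 and 7 may be diastereomer mixtures; their stereocentres are erased in steps 4 and 5, and the target has none.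

## Route

Step 1
Reactants: 1 3,4,5-tris(benzyloxy)benzaldehyde
Product: 3 3,4,5-tris(benzyloxy)phenol, via aryl formate 2 (not isolated)
Conditions: mCPBA, CH2Cl2, 0 °C → rt; then K2CO3 (cat.), MeOH, rt
Reagents that add atoms: mCPBA, O=C(OO)c1cccc(Cl)c1
Why: Baeyer–Villiger (Dakin-type) oxidation, in which the electron-rich aryl group migrates to give formate 2, which catalytic carbonate in methanol transesterifies to the phenol while the benzyl ethers stay intact.

Step 2
Reactants: 4 4-(benzyloxy)benzaldehyde; 5 tert-butyl chloroacetate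
Product: 6 tert-butyl trans-3-[4-(benzyloxy)phenyl]oxirane-2-carboxylate (racemic)
Conditions: KOtBu, THF, −10 °C → rt
Reagents that add atoms: none
Why: Darzens glycidic ester condensation, in which the bulky tert-butyl ester resists transesterification and self-condensation and the trans epoxide should predominate (its configuration is of no consequence later).

Step 3
Reactants: 6 tert-butyl trans-3-[4-(benzyloxy)phenyl]oxirane-2-carboxylate; 3 3,4,5-tris(benzyloxy)phenol
Product: 7 tert-butyl (2R*,3R*)-3-[4-(benzyloxy)phenyl]-2-hydroxy-3-[3,4,5-tris(benzyloxy)phenoxy]propanoate (racemic)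
Conditions: Cs2CO3 (0.2 equiv), DMF, 60 °C
Reagents that add atoms: none
Why: Base-catalysed epoxide opening in which the phenoxide attacks C3, the benzylic carbon activated by the para-benzyloxy group and not adjacent to the ester, by SN2 with inversion; the product alkoxide deprotonates the next phenol so the carbonate stays catalytic, and the free phenoxide in DMF should alkylate on oxygen.

Step 4
Reactants: 7 tert-butyl (2R*,3R*)-3-[4-(benzyloxy)phenyl]-2-hydroxy-3-[3,4,5-tris(benzyloxy)phenoxy]propanoate
Product: 8 tert-butyl 3-[4-(benzyloxy)phenyl]-2-oxo-3-[3,4,5-tris(benzyloxy)phenoxy]propanoate (racemic)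
Conditions: Dess–Martin periodinane (1.3 equiv), CH2Cl2, 0 °C → rt; used crude
Reagents that add atoms: none
Why: Dess–Martin oxidation of a secondary α-hydroxy ester to the α-keto ester under near-neutral conditions that leave the aryl ethers and the tert-butyl ester untouched and remove the C2 stereocentre.

Step 5
Reactants: 8 tert-butyl 3-[4-(benzyloxy)phenyl]-2-oxo-3-[3,4,5-tris(benzyloxy)phenoxy]propanoate
Product: 9 tert-butyl (E)-2-acetoxy-3-[4-(benzyloxy)phenyl]-3-[3,4,5-tris(benzyloxy)phenoxy]prop-2-enoate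
Conditions: Ac2O, Et3N, DMAP (cat.), CH2Cl2, 0 °C → rt
Reagents that add atoms: acetic anhydride, CC(=O)OC(C)=O
Why: Enol acetylation (O-acylation of the enolate) of an α-keto ester whose C3–H is acidified by the ketone, the aryl ring and the aryloxy group, as known for arylpyruvates; the E isomer, with the ester cis to the small aryloxy oxygen, is expected to prevail, and any Z isomer is carried on because the two interconvert in acid in steps 6 and 7.

Step 6
Reactants: 9 tert-butyl (E)-2-acetoxy-3-[4-(benzyloxy)phenyl]-3-[3,4,5-tris(benzyloxy)phenoxy]prop-2-enoate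
Product: 10 (E)-2-acetoxy-3-[4-(benzyloxy)phenyl]-3-[3,4,5-tris(benzyloxy)phenoxy]prop-2-enoic acid
Conditions: CF3CO2H/CH2Cl2 (1:4), 0 °C → rt; co-evaporation with toluene
Reagents that add atoms: none
Why: Acidolysis of the tert-butyl ester with loss of 2-methylpropene in an anhydrous medium that spares the enol acetate, the electron-poor enol ether and the benzyl ethers; the open positions of ring A are each flanked by two oxygen substituents and so are hindered toward the tert-butyl cation.

Step 7
Reactants: 10 (E)-2-acetoxy-3-[4-(benzyloxy)phenyl]-3-[3,4,5-tris(benzyloxy)phenoxy]prop-2-enoic acid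
Product: 12 5,6,7-tris(benzyloxy)-2-[4-(benzyloxy)phenyl]-4-oxo-4H-chromen-3-yl acetate, via mixed trifluoroacetic anhydride 11 (not isolated)
Conditions: (CF3CO)2O (2.5 equiv), CH2Cl2, 0 °C → rt
Reagents that add atoms: none
Why: Trifluoroacetic anhydride converts acid 10 into acyl trifluoroacetate 11, which ionises toward an acylium ion that is attacked by the ortho carbon of the tris(benzyloxy)phenoxy ring (Wheland intermediate, then loss of a proton) to form C4–C4a. The closest known reaction type is the Ruhemann flavone synthesis, the intramolecular Friedel–Crafts acylation of β-aryloxycinnamic acids, run here with the mild anhydride activation used to close aryloxy acids to chromanones and xanthones. Ring C closes in a six-membered exo mode at the acyl carbon (6-exo-trig on the mixed anhydride, 6-exo-dig if the free acylium ion reacts), and no stereocentre is formed. Site selectivity on ring A is secured by symmetry, since the two ortho carbons are equivalent and each is activated by three oxygens (ortho, ortho and para), so only the 5,6,7-trioxygenated chromone can result. The closure needs the carboxyl cis to the aryloxy group, which the E isomer has, and in the activated species the C2–C3 bond gains single-bond character (positive charge shared by the aryloxy oxygen and the para-benzyloxyphenyl ring), so any Z isomer can rotate into the reactive geometry. Closure onto ring B would require attack at a carbon meta to its only oxygen and would give a strained indenone, so it should not compete, and the enol acetate and benzyl ethers should tolerate the trifluoroacetic acid released at or below room temperature.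

Step 8
Reactants: 12 5,6,7-tris(benzyloxy)-2-[4-(benzyloxy)phenyl]-4-oxo-4H-chromen-3-yl acetate
Product: 13 5,6,7-tris(benzyloxy)-2-[4-(benzyloxy)phenyl]-3-hydroxy-4H-chromen-4-one
Conditions: K2CO3 (cat.), MeOH/THF (1:1), 0 °C → rt
Reagents that add atoms: none
Why: Base-catalysed methanolysis (transesterification) of an enol-type acetate, by far the most labile group present; the benzyl ethers and the chromone ring are unaffected at room temperature.

Step 9
Reactants: 13 5,6,7-tris(benzyloxy)-2-[4-(benzyloxy)phenyl]-3-hydroxy-4H-chromen-4-one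
Product: 14 triethylammonium 5,6,7-tris(benzyloxy)-2-[4-(benzyloxy)phenyl]-4-oxo-4H-chromen-3-yl sulfate
Conditions: SO3·NEt3 (5 equiv), Et3N, DMF, 60 °C
Reagents that add atoms: sulfur trioxide–triethylamine complex, CC[N+](CC)(CC)S(=O)(=O)[O-]
Why: O-sulfonation of the only free hydroxyl by a sulfur trioxide–amine complex, the standard sulfation of phenols and flavonols; triethylamine forms the flavonolate, which breaks the hydrogen bond to the C4 carbonyl, and keeps the product as its stable triethylammonium salt.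

Step 10
Reactants: 14 triethylammonium 5,6,7-tris(benzyloxy)-2-[4-(benzyloxy)phenyl]-4-oxo-4H-chromen-3-yl sulfate
Product: 16 5,6,7-trihydroxy-2-(4-hydroxyphenyl)-4-oxo-4H-chromen-3-yl hydrogen sulfate, via triethylammonium salt 15 (not isolated)
Conditions: H2 (1 atm), 10% Pd/C, MeOH/THF (1:1), rt; filtration under Ar; then Dowex 50WX8 (H+ form), MeOH/H2O, 0 °C; freeze-drying
Reagents that add atoms: none
Why: Catalytic hydrogenolysis of the four benzyl aryl ethers, to which the aryl sulfate salt and the tetrasubstituted C2–C3 double bond should be inert at one atmosphere, followed by exchange of triethylammonium for a proton on the sulfonic acid resin in the cold; the free acid is freeze-dried at once under argon to limit self-catalysed hydrolysis and air oxidation of the 5,6,7-triol.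

## Compound list

1 | 3,4,5-tris(benzyloxy)benzaldehyde | O=Cc1cc(OCc2ccccc2)c(OCc2ccccc2)c(OCc2ccccc2)c1 | starting material
2 | 3,4,5-tris(benzyloxy)phenyl formate | O=COc1cc(OCc2ccccc2)c(OCc2ccccc2)c(OCc2ccccc2)c1 | intermediate (not isolated)
3 | 3,4,5-tris(benzyloxy)phenol | Oc1cc(OCc2ccccc2)c(OCc2ccccc2)c(OCc2ccccc2)c1 | intermediate
4 | 4-(benzyloxy)benzaldehyde | O=Cc1ccc(OCc2ccccc2)cc1 | starting material
5 | tert-butyl chloroacetate | ClCC(=O)OC(C)(C)C | starting material
6 | tert-butyl trans-3-[4-(benzyloxy)phenyl]oxirane-2-carboxylate (racemic; 2R,3S enantiomer drawn) | CC(C)(C)OC(=O)[C@@H]1O[C@H]1c1ccc(OCc2ccccc2)cc1 | intermediate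
7 | tert-butyl (2R*,3R*)-3-[4-(benzyloxy)phenyl]-2-hydroxy-3-[3,4,5-tris(benzyloxy)phenoxy]propanoate (racemic; 2R,3R enantiomer drawn) | CC(C)(C)OC(=O)[C@H](O)[C@H](Oc1cc(OCc2ccccc2)c(OCc2ccccc2)c(OCc2ccccc2)c1)c1ccc(OCc2ccccc2)cc1 | intermediate
8 | tert-butyl 3-[4-(benzyloxy)phenyl]-2-oxo-3-[3,4,5-tris(benzyloxy)phenoxy]propanoate (racemic, C3 configurationally labile) | CC(C)(C)OC(=O)C(=O)C(Oc1cc(OCc2ccccc2)c(OCc2ccccc2)c(OCc2ccccc2)c1)c1ccc(OCc2ccccc2)cc1 | intermediate
9 | tert-butyl (E)-2-acetoxy-3-[4-(benzyloxy)phenyl]-3-[3,4,5-tris(benzyloxy)phenoxy]prop-2-enoate (ester cis to aryloxy) | CC(C)(C)OC(=O)/C(OC(C)=O)=C(\Oc1cc(OCc2ccccc2)c(OCc2ccccc2)c(OCc2ccccc2)c1)c1ccc(OCc2ccccc2)cc1 | intermediate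
10 | (E)-2-acetoxy-3-[4-(benzyloxy)phenyl]-3-[3,4,5-tris(benzyloxy)phenoxy]prop-2-enoic acid (carboxyl cis to aryloxy) | OC(=O)/C(OC(C)=O)=C(\Oc1cc(OCc2ccccc2)c(OCc2ccccc2)c(OCc2ccccc2)c1)c1ccc(OCc2ccccc2)cc1 | intermediate (key-step precursor)
11 | (E)-2-acetoxy-3-[4-(benzyloxy)phenyl]-3-[3,4,5-tris(benzyloxy)phenoxy]prop-2-enoic trifluoroacetic anhydride | O=C(OC(=O)C(F)(F)F)/C(OC(C)=O)=C(\Oc1cc(OCc2ccccc2)c(OCc2ccccc2)c(OCc2ccccc2)c1)c1ccc(OCc2ccccc2)cc1 | intermediate (not isolated)
12 | 5,6,7-tris(benzyloxy)-2-[4-(benzyloxy)phenyl]-4-oxo-4H-chromen-3-yl acetate | CC(=O)Oc1c(-c2ccc(OCc3ccccc3)cc2)oc2cc(OCc3ccccc3)c(OCc3ccccc3)c(OCc3ccccc3)c2c1=O | intermediate (key-step product)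
13 | 5,6,7-tris(benzyloxy)-2-[4-(benzyloxy)phenyl]-3-hydroxy-4H-chromen-4-one | O=c1c(O)c(-c2ccc(OCc3ccccc3)cc2)oc2cc(OCc3ccccc3)c(OCc3ccccc3)c(OCc3ccccc3)c12 | intermediate
14 | triethylammonium 5,6,7-tris(benzyloxy)-2-[4-(benzyloxy)phenyl]-4-oxo-4H-chromen-3-yl sulfate | CC[NH+](CC)CC.[O-]S(=O)(=O)Oc1c(-c2ccc(OCc3ccccc3)cc2)oc2cc(OCc3ccccc3)c(OCc3ccccc3)c(OCc3ccccc3)c2c1=O | intermediate
15 | triethylammonium 5,6,7-trihydroxy-2-(4-hydroxyphenyl)-4-oxo-4H-chromen-3-yl sulfate | CC[NH+](CC)CC.[O-]S(=O)(=O)Oc1c(-c2ccc(O)cc2)oc2cc(O)c(O)c(O)c2c1=O | intermediate (not isolated)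
16 | 5,6,7-trihydroxy-2-(4-hydroxyphenyl)-4-oxo-4H-chromen-3-yl hydrogen sulfate | O=c1c(OS(=O)(=O)O)c(-c2ccc(O)cc2)oc2cc(O)c(O)c(O)c12 | target

## Step count and risks

Total steps: 10. Longest linear sequence: 9 steps (from 4 through steps 2–10; the branch from 1, steps 1 and 3–10, is equally long).

**Step 7 (key step).** The donor-stabilised (push–pull) mixed anhydride may ionise too slowly. Acid-induced loss of benzyl ethers, trifluoroacetylation of ring A, or capture of the acyl cation by the neighbouring acetoxy carbonyl could then outrun ring closure. The fallback sets out from phenol 3 and aldehyde 4 and returns at flavonol 13. It forms the C4–C4a bond intermolecularly and closes ring C at O1–C2 instead. Ortho C-acetylation of 3 (Ac2O, BF3·OEt2, 0 °C → rt; the two ortho carbons are again equivalent) should give 1-[2,3,4-tris(benzyloxy)-6-hydroxyphenyl]ethanone F1. Claisen–Schmidt condensation with 4 (KOH, EtOH) should give (E)-1-[2,3,4-tris(benzyloxy)-6-hydroxyphenyl]-3-[4-(benzyloxy)phenyl]prop-2-en-1-one F2. Oxidative cyclisation (I2 cat., DMSO, 120 °C) should give 5,6,7-tris(benzyloxy)-2-[4-(benzyloxy)phenyl]-4H-chromen-4-one F3. Epoxidation with dimethyldioxirane (acetone/CH2Cl2, 0 °C) should give 5,6,7-tris(benzyloxy)-2-[4-(benzyloxy)phenyl]-2,3-epoxychroman-4-one F4, which catalytic TsOH should open to 13. The route resumes at step 9.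

**Step 3.** Chemoselectivity of the epoxide opening may be poor. The electron-rich phenol could be alkylated on carbon through a benzylic cation, or the base could isomerise the glycidate to the arylpyruvate before O-attack at C3. The fallback sets out from aldehyde 4 and phenol 3, returns at keto ester 8, and replaces steps 2–4. Darzens condensation of 4 with tert-butyl dichloroacetate (KOtBu, THF, −20 °C → rt) should give tert-butyl 3-[4-(benzyloxy)phenyl]-2-chlorooxirane-2-carboxylate F5. This rearranges in the flask, by chloride shift with epoxide opening, to tert-butyl 3-[4-(benzyloxy)phenyl]-3-chloro-2-oxopropanoate F6. Williamson-type displacement of the benzylic α-keto chloride by 3 (K2CO3, acetone, rt) should then give 8 directly.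

**Step 6.** The tert-butyl cation may be captured by the benzyloxyphenyl ring, or benzyl ethers and the enol ether may be partly lost in trifluoroacetic acid. The fallback sets out from aldehyde 4 and returns at acid 10. It carries an allyl ester that is removed under neutral conditions. Darzens condensation of 4 with allyl chloroacetate (LiN(SiMe3)2, THF, −78 °C → rt) should give allyl trans-3-[4-(benzyloxy)phenyl]oxirane-2-carboxylate F7. Opening with 3 under the conditions of step 3 should give allyl (2R*,3R*)-3-[4-(benzyloxy)phenyl]-2-hydroxy-3-[3,4,5-tris(benzyloxy)phenoxy]propanoate F8. Dess–Martin oxidation should give allyl 3-[4-(benzyloxy)phenyl]-2-oxo-3-[3,4,5-tris(benzyloxy)phenoxy]propanoate F9. Enol acetylation as in step 5 should give allyl (E)-2-acetoxy-3-[4-(benzyloxy)phenyl]-3-[3,4,5-tris(benzyloxy)phenoxy]prop-2-enoate F10. Deallylation (Pd(PPh3)4 cat., PhSiH3, CH2Cl2, rt) should then release 10 without acid or nucleophilic amine.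

## Further compounds

F1 | step 7 | 1-[2,3,4-tris(benzyloxy)-6-hydroxyphenyl]ethanone | CC(=O)c1c(O)cc(OCc2ccccc2)c(OCc2ccccc2)c1OCc1ccccc1
F2 | step 7 | (E)-1-[2,3,4-tris(benzyloxy)-6-hydroxyphenyl]-3-[4-(benzyloxy)phenyl]prop-2-en-1-one | O=C(/C=C/c1ccc(OCc2ccccc2)cc1)c1c(O)cc(OCc2ccccc2)c(OCc2ccccc2)c1OCc1ccccc1
F3 | step 7 | 5,6,7-tris(benzyloxy)-2-[4-(benzyloxy)phenyl]-4H-chromen-4-one | O=c1cc(-c2ccc(OCc3ccccc3)cc2)oc2cc(OCc3ccccc3)c(OCc3ccccc3)c(OCc3ccccc3)c12
F4 | step 7 | 5,6,7-tris(benzyloxy)-2-[4-(benzyloxy)phenyl]-2,3-epoxychroman-4-one (racemic, cis-fused; one enantiomer drawn) | O=C1[C@H]2O[C@@]2(c2ccc(OCc3ccccc3)cc2)Oc2cc(OCc3ccccc3)c(OCc3ccccc3)c(OCc3ccccc3)c12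
F5 | step 3 | tert-butyl 3-[4-(benzyloxy)phenyl]-2-chlorooxirane-2-carboxylate (racemic diastereomer mixture, not isolated) | CC(C)(C)OC(=O)C1(Cl)OC1c1ccc(OCc2ccccc2)cc1
F6 | step 3 | tert-butyl 3-[4-(benzyloxy)phenyl]-3-chloro-2-oxopropanoate (racemic) | CC(C)(C)OC(=O)C(=O)C(Cl)c1ccc(OCc2ccccc2)cc1
F7 | step 6 | allyl trans-3-[4-(benzyloxy)phenyl]oxirane-2-carboxylate (racemic; 2R,3S enantiomer drawn) | C=CCOC(=O)[C@@H]1O[C@H]1c1ccc(OCc2ccccc2)cc1
F8 | step 6 | allyl (2R*,3R*)-3-[4-(benzyloxy)phenyl]-2-hydroxy-3-[3,4,5-tris(benzyloxy)phenoxy]propanoate (racemic; 2R,3R enantiomer drawn) | C=CCOC(=O)[C@H](O)[C@H](Oc1cc(OCc2ccccc2)c(OCc2ccccc2)c(OCc2ccccc2)c1)c1ccc(OCc2ccccc2)cc1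
F9 | step 6 | allyl 3-[4-(benzyloxy)phenyl]-2-oxo-3-[3,4,5-tris(benzyloxy)phenoxy]propanoate (racemic) | C=CCOC(=O)C(=O)C(Oc1cc(OCc2ccccc2)c(OCc2ccccc2)c(OCc2ccccc2)c1)c1ccc(OCc2ccccc2)cc1
F10 | step 6 | allyl (E)-2-acetoxy-3-[4-(benzyloxy)phenyl]-3-[3,4,5-tris(benzyloxy)phenoxy]prop-2-enoate | C=CCOC(=O)/C(OC(C)=O)=C(\Oc1cc(OCc2ccccc2)c(OCc2ccccc2)c(OCc2ccccc2)c1)c1ccc(OCc2ccccc2)cc1
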